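**Strategy.** The route rests on cutting the bond between C5 of the dibenzo[7]annulene (the CH shared by the seven-membered ring and the fused dihydrofuran) and the central-ring carbon that is ortho to one furan oxygen and para to the other. That carbon is a highly nucleophilic position of a free resorcinol, and C5 is a latent trans-stilbene-oxide carbon. The key step is a 7-exo Friedel–Crafts opening of an enantiopure oxirane: it closes the carbocycle and sets C5 by inversion. Its precursor is an open (Z)-stilbene bearing the oxirane and an uncyclized dihydrofuran arm. Both furans then close by Mitsunobu etherification; the 2,4-dihydroxyphenyl ring enters last by hydroarylation.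

Key step: step 10

Labels used below: central ring = the benzene ring that carries both furan oxygens; ring B = the other benzo ring of the seven-membered ring; C5, C10, C11 = sp3 carbons of the 5H-dibenzo[a,d][7]annulene (C5 between the benzo rings, C10 on ring B, C11 on the central ring).
Assumption: the D-fructose-derived Shi ketone is taken to give the (2R,3R)-oxirane, as it does with trans-stilbene; if the sense were opposite, the enantiomeric ketone would be used.

**Step 1**
Reactants: 1 3,5-bis(benzyloxy)benzyl bromide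
Product: 2 diethyl [3,5-bis(benzyloxy)benzyl]phosphonate
Conditions: P(OEt)3, neat, 140 °C
Reagents that add atoms: triethyl phosphite, CCOP(OCC)OCC
Why: Michaelis–Arbuzov reaction of the primary benzylic bromide with triethyl phosphite should give the phosphonate cleanly; no stereocentre is formed.

**Step 2**
Reactants: 2 phosphonate; 3 4-hydroxybenzaldehyde
Product: 4 (E)-4-{2-[3,5-bis(benzyloxy)phenyl]ethenyl}phenol
Conditions: KOtBu (2.2 equiv), DMF, 0 °C to rt
Reagents that add atoms: none
Why: Horner–Wadsworth–Emmons olefination of the benzylic phosphonate anion with the aldehyde (carried as its phenoxide) should give the E-stilbene; no stereocentre is formed.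

**Step 3**
Reactants: 4 hydroxystilbene
Product: 5 (E)-4-{2-[3,5-bis(benzyloxy)phenyl]ethenyl}phenyl methanesulfonate
Conditions: MsCl, Et3N, CH2Cl2, 0 °C
Reagents that add atoms: methanesulfonyl chloride, CS(=O)(=O)Cl
Why: O-sulfonylation of the only free phenol installs an electron-withdrawing stand-in for the 4-hydroxy group, so that the carbon next to this ring resists ionization in steps 6, 10 and 12.

**Step 4**
Reactants: 5 stilbene mesylate
Product: 6 4-{(2R,3R)-3-[3,5-bis(benzyloxy)phenyl]oxiran-2-yl}phenyl methanesulfonate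
Conditions: D-fructose-derived Shi ketone (30 mol%), Oxone, K2CO3, Bu4NHSO4, MeCN–DMM/aq. borate buffer (pH 10.5), 0 °C
Reagents that add atoms: Oxone (potassium peroxymonosulfate), [K+].[O-]S(=O)(=O)OO
Why: Shi asymmetric epoxidation of a trans-stilbene, in which the chiral dioxirane should deliver oxygen to the alkene face that gives the (2R,3R)-oxirane; these two centres later become C3 and C2 of each dihydrofuran.

**Step 5**
Reactants: 7 3,5-dihydroxybenzaldehyde
Product: 8 5-ethynylbenzene-1,3-diol
Conditions: Ohira–Bestmann reagent, K2CO3, MeOH, rt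
Reagents that add atoms: dimethyl (1-diazo-2-oxopropyl)phosphonate, CC(=O)C(=[N+]=[N-])P(=O)(OC)OC
Why: Ohira–Bestmann (Seyferth–Gilbert) homologation converts the aldehyde into the terminal alkyne; the meta-phenoxides do not deactivate the carbonyl by resonance, and no stereocentre is formed.

**Step 6**
Reactants: 8 ethynylresorcinol; 6 trans-oxirane mesylate
Product: 9 4-{(1S,2R)-2-[3,5-bis(benzyloxy)phenyl]-2-(2-ethynyl-4,6-dihydroxyphenyl)-1-hydroxyethyl}phenyl methanesulfonate
Conditions: HFIP, 0 °C to rt, oxirane added slowly to the ethynylresorcinol held in excess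
Reagents that add atoms: none
Why: Fluoroalcohol-promoted Friedel–Crafts arylation of the oxirane is a 1:1 addition with no by-product (the surplus resorcinol is recovered unchanged), in which the resorcinol carbon para to one OH and ortho to the slim ethynyl group should attack the benzylic carbon next to the bis(benzyloxy)phenyl ring (the carbon next to the mesyloxyphenyl ring is deactivated) with inversion, setting the diarylmethine centre (R) and leaving the carbinol centre untouched (S by CIP).

**Step 7**
Reactants: 6 oxirane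
Product: 10 4-{(2R,3R)-3-[3,5-bis(benzyloxy)-2-iodophenyl]oxiran-2-yl}phenyl methanesulfonate
Conditions: NIS, MeCN, 0 °C to rt, dark
Reagents that add atoms: N-iodosuccinimide, O=C1CCC(=O)N1I
Why: Electrophilic aromatic iodination of the 1,3-dialkoxybenzene ring at the position para to one benzyloxy group and next to the oxirane-bearing carbon; neutral NIS should spare the deactivated oxirane, whose centres are unaffected.

**Step 8**
Reactants: 9 alkynyl diol; 10 iodo oxirane
Product: 11 diarylalkyne (ethynyl carbon of 9 joined to C2 of the iodinated ring of 10)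
Conditions: PdCl2(PPh3)2 (5 mol%), CuI (10 mol%), Et3N, THF, rt to 40 °C
Reagents that add atoms: none
Why: Sonogashira coupling of the aryl iodide with the terminal alkyne; free phenols, the secondary alcohol, aryl mesylates and the oxirane are tolerated, and no stereocentre is touched.

**Step 9**
Reactants: 11 diarylalkyne
Product: 12 (Z)-stilbene oxirane
Conditions: H2 (1 atm), Lindlar catalyst, quinoline, EtOAc, rt
Reagents that add atoms: none
Why: Lindlar semihydrogenation adds H2 syn to the diarylalkyne and should stop at the (Z)-alkene, the geometry that brings the central ring within reach of the oxirane; benzyl ethers and the oxirane should survive the poisoned catalyst.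

**Step 10**
Reactants: 12 (Z)-stilbene oxirane
Product: 13 5H-dibenzo[a,d][7]annulene triol-type intermediate (C5 R, carbinol on C5 S)
Conditions: Sc(OTf)3 (5 mol%), HFIP/CH2Cl2 (1:4), 2 mM, −20 to 0 °C
Reagents that add atoms: none
Why: Sc(OTf)3/HFIP activates the oxirane, and the central-ring carbon lying between the alkene-bearing carbon and a free OH (and para to the second OH) attacks the ring-B benzylic oxirane carbon from the back, so the new aryl–C5 bond closes the dibenzo[7]annulene in one SN2-like Friedel–Crafts event. The closest known reaction type is the intramolecular epoxy–arene (Friedel–Crafts) cyclization used to build benzo-fused seven-membered rings in stilbene-oligomer chemistry. The ring closes in the 7-exo-tet mode; the 8-endo alternative would need attack at the carbon deactivated by the 4-mesyloxyphenyl group. The only new stereocentre, C5, arises by inversion of the oxirane carbon installed in the Shi epoxidation and is therefore reagent-controlled (5R), while the neighbouring carbinol carbon keeps its configuration (S by CIP). The step needs site selectivity on both partners: the (Z)-alkene tether puts only this one free ortho carbon within reach, and the electron-poor aryl group on the distal carbon should suppress Meinwald rearrangement and distal opening.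

**Step 11**
Reactants: 13 annulene with two secondary alcohols and two phenols
Product: 14 bis(dihydrobenzofuran) with the C10=C11 alkene
Conditions: PPh3, DIAD, THF, 0 °C to rt
Reagents that add atoms: none
Why: Twofold intramolecular Mitsunobu etherification (5-exo-tet), in which each phenol displaces the activated secondary benzylic alcohol beside it with inversion (S to R), should give both trans-2,3-diaryl-2,3-dihydrobenzofurans, the electron-poor aryl groups disfavouring an SN1 pathway.

**Step 12**
Reactants: 14 bis(dihydrobenzofuran) alkene; 15 resorcinol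
Product: 16 C10-(2,4-dihydroxyphenyl) adduct (10R)
Conditions: TsOH·H2O (20 mol%), HFIP/CH2Cl2 (1:1), 0 °C, alkene added slowly to a large excess of resorcinol
Reagents that add atoms: none
Why: Acid-catalysed Friedel–Crafts hydroarylation is a 1:1 addition with no by-product (the surplus resorcinol is recovered unchanged), in which protonation at C11 gives the C10 cation stabilised by the ortho- and para-benzyloxy groups of ring B and resorcinol should attack through its C4 along the pseudo-axial direction (the fused dihydrofuran holds the C5 substituent pseudo-equatorial, and an equatorial aryl at C10 would clash with the neighbouring benzyloxy group), setting C10 (R).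

**Step 13**
Reactants: 16 bis-mesylate
Product: 17 diphenol (both mesylates cleaved)
Conditions: LDA (8 equiv), THF, −78 to 0 °C; aq. NH4Cl
Reagents that add atoms: none
Why: Base-mediated aryl mesylate cleavage: LDA deprotonates the mesyl methyl groups and loss of sulfene releases the two phenoxides at low temperature, without touching benzyl ethers or stereocentres.

**Step 14**
Reactants: 17 tetrabenzyl ether
Product: 18 CNP0154047.1
Conditions: BCl3, pentamethylbenzene, CH2Cl2, −78 °C; aqueous work-up
Reagents that add atoms: none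
Why: Lewis-acid debenzylation with pentamethylbenzene as cation scavenger should cleave the four benzyl ethers at −78 °C, conditions mild enough for the dihydrobenzofurans; no stereocentre is touched.

**Compound list**

1 | 3,5-bis(benzyloxy)benzyl bromide | BrCc1cc(OCc2ccccc2)cc(OCc2ccccc2)c1 | starting material
2 | diethyl [3,5-bis(benzyloxy)benzyl]phosphonate | CCOP(=O)(OCC)Cc1cc(OCc2ccccc2)cc(OCc2ccccc2)c1 | intermediate
3 | 4-hydroxybenzaldehyde | O=Cc1ccc(O)cc1 | starting material
4 | (E)-4-{2-[3,5-bis(benzyloxy)phenyl]ethenyl}phenol | Oc1ccc(/C=C/c2cc(OCc3ccccc3)cc(OCc3ccccc3)c2)cc1 | intermediate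
5 | (E)-4-{2-[3,5-bis(benzyloxy)phenyl]ethenyl}phenyl methanesulfonate | CS(=O)(=O)Oc1ccc(/C=C/c2cc(OCc3ccccc3)cc(OCc3ccccc3)c2)cc1 | intermediate
6 | 4-{(2R,3R)-3-[3,5-bis(benzyloxy)phenyl]oxiran-2-yl}phenyl methanesulfonate (trans) | CS(=O)(=O)Oc1ccc([C@H]2O[C@@H]2c2cc(OCc3ccccc3)cc(OCc3ccccc3)c2)cc1 | intermediate
7 | 3,5-dihydroxybenzaldehyde | O=Cc1cc(O)cc(O)c1 | starting material
8 | 5-ethynylbenzene-1,3-diol | C#Cc1cc(O)cc(O)c1 | intermediate
9 | 4-{(1S,2R)-2-[3,5-bis(benzyloxy)phenyl]-2-(2-ethynyl-4,6-dihydroxyphenyl)-1-hydroxyethyl}phenyl methanesulfonate | CS(=O)(=O)Oc1ccc([C@@H](O)[C@H](c2cc(OCc3ccccc3)cc(OCc3ccccc3)c2)c2c(O)cc(O)cc2C#C)cc1 | intermediate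
10 | 4-{(2R,3R)-3-[3,5-bis(benzyloxy)-2-iodophenyl]oxiran-2-yl}phenyl methanesulfonate | CS(=O)(=O)Oc1ccc([C@H]2O[C@@H]2c2cc(OCc3ccccc3)cc(OCc3ccccc3)c2I)cc1 | intermediate
11 | 4-[(2R,3R)-3-{3,5-bis(benzyloxy)-2-[(2-{(1R,2S)-1-[3,5-bis(benzyloxy)phenyl]-2-hydroxy-2-[4-(mesyloxy)phenyl]ethyl}-3,5-dihydroxyphenyl)ethynyl]phenyl}oxiran-2-yl]phenyl methanesulfonate | CS(=O)(=O)Oc1ccc([C@@H](O)[C@H](c2cc(OCc3ccccc3)cc(OCc3ccccc3)c2)c2c(O)cc(O)cc2C#Cc2c(OCc3ccccc3)cc(OCc3ccccc3)cc2[C@H]2O[C@@H]2c2ccc(OS(C)(=O)=O)cc2)cc1 | intermediate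
12 | (Z)-ethene-1,2-diyl analogue of 11 (alkyne reduced to the cis-alkene; the four stereocentres unchanged) | CS(=O)(=O)Oc1ccc([C@@H](O)[C@H](c2cc(OCc3ccccc3)cc(OCc3ccccc3)c2)c2c(O)cc(O)cc2/C=C\c2c(OCc3ccccc3)cc(OCc3ccccc3)cc2[C@H]2O[C@@H]2c2ccc(OS(C)(=O)=O)cc2)cc1 | intermediate
13 | 5H-dibenzo[a,d][7]annulene with the C10=C11 alkene: 2,4-dihydroxy on the central ring, 7,9-bis(benzyloxy) on ring B; C1 bears the (1R,2S)-1-[3,5-bis(benzyloxy)phenyl]-2-hydroxy-2-[4-(mesyloxy)phenyl]ethyl arm; C5 (R) bears the (S)-hydroxy[4-(mesyloxy)phenyl]methyl group | CS(=O)(=O)Oc1ccc([C@@H](O)[C@H](c2cc(OCc3ccccc3)cc(OCc3ccccc3)c2)c2c(O)cc(O)c3c2C=Cc2c(OCc4ccccc4)cc(OCc4ccccc4)cc2[C@H]3[C@H](O)c2ccc(OS(C)(=O)=O)cc2)cc1 | intermediate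
14 | bis(dihydrobenzofuran): 13 with O2 bonded to the arm carbinol carbon and O4 bonded to the carbinol carbon on C5; both furans trans, (2R,3R), each with 2-[4-(mesyloxy)phenyl]; C5 (R); C10=C11 retained | CS(=O)(=O)Oc1ccc([C@@H]2Oc3cc4c5c(c3[C@H]2c2cc(OCc3ccccc3)cc(OCc3ccccc3)c2)C=Cc2c(OCc3ccccc3)cc(OCc3ccccc3)cc2[C@H]5[C@H](c2ccc(OS(C)(=O)=O)cc2)O4)cc1 | intermediate
15 | resorcinol | Oc1cccc(O)c1 | starting material
16 | 14 with H added at C11 and a 2,4-dihydroxyphenyl group at C10 (10R); all five stereocentres R | CS(=O)(=O)Oc1ccc([C@@H]2Oc3cc4c5c(c3[C@H]2c2cc(OCc3ccccc3)cc(OCc3ccccc3)c2)C[C@H](c2ccc(O)cc2O)c2c(OCc3ccccc3)cc(OCc3ccccc3)cc2[C@H]5[C@H](c2ccc(OS(C)(=O)=O)cc2)O4)cc1 | intermediate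
17 | 16 with both mesylates cleaved to 4-hydroxyphenyl groups (four benzyl ethers remain) | Oc1ccc([C@@H]2Oc3cc4c5c(c3[C@H]2c2cc(OCc3ccccc3)cc(OCc3ccccc3)c2)C[C@H](c2ccc(O)cc2O)c2c(OCc3ccccc3)cc(OCc3ccccc3)cc2[C@H]5[C@H](c2ccc(O)cc2)O4)cc1 | intermediate
18 | CNP0154047.1: all-R pentacycle with two trans-2-(4-hydroxyphenyl)dihydrofurans on the central ring, 3,5-dihydroxyphenyl on the free furan C3, and 10R-(2,4-dihydroxyphenyl) on the seven-membered ring | Oc1ccc([C@@H]2Oc3cc4c5c(c3[C@H]2c2cc(O)cc(O)c2)C[C@H](c2ccc(O)cc2O)c2c(O)cc(O)cc2[C@H]5[C@H](c2ccc(O)cc2)O4)cc1 | target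

**Totals.** 14 steps in all; longest linear sequence 12 steps (steps 1–4, then 6 or 7, then 8–14).

**Steps most likely to fail**

Step 10. The oxirane may rearrange by a Meinwald shift or open at the distal carbon, and the acid may isomerize or oligomerize the electron-rich (Z)-alkene before the ring closes. The fallback makes the same aryl–C5 bond intermolecularly and closes the seven-membered ring by olefin metathesis. It sets out from 9 and 10 and comes back at 13. Lindlar semihydrogenation of 9 should give the styrene F1. Suzuki–Miyaura vinylation of 10 with potassium vinyltrifluoroborate should give the vinyl oxirane F2. HFIP-promoted arylation of F2 by F1, at its free carbon ortho to the vinyl group and with inversion, should give the diene F3. Ring-closing metathesis of F3 with a second-generation ruthenium benzylidene catalyst should then give 13.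

Step 12. The C10 cation may be captured by the neighbouring bis(benzyloxy)phenyl ring or by a second molecule, resorcinol may be alkylated twice, and facial control may be incomplete. The fallback brings the 2,4-dihydroxyphenyl ring in as part of a stilbene and closes the seven-membered ring last through the C10–aryl bond. It sets out from 6 and comes back at 16. Twofold HFIP arylation of 6 by commercial 5-bromoresorcinol (at C4 and C6) should give the tetraol F4. Twofold Mitsunobu closure should give the C2-symmetric bis(dihydrobenzofuran) bromide F5. Suzuki–Miyaura vinylation should give the styrene F6, and a Heck reaction with commercial 4-iodoresorcinol the (E)-stilbene F7. Acid (TsOH, HFIP/CH2Cl2) should then protonate the stilbene, and either of the two equivalent bis(benzyloxy)phenyl rings attacks the cation next to the dihydroxyphenyl ring to give 16.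

Step 11. The activated secondary benzylic alcohols may undergo β-elimination to triaryl alkenes, or the second closure may stall. The fallback closes the furans by an SN1 pathway instead of SN2. It sets out from 13 and comes back at 17. LDA cleavage of both mesylates should give the tetraphenol F8. Acid (TsOH, HFIP) in the presence of resorcinol 15 should then ionize the two 4-hydroxybenzylic alcohols, close both furans to the thermodynamically favoured trans isomers, and effect the hydroarylation in the same flask, giving 17.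

**Further compounds**

F1 | step 10 | 4-{(1S,2R)-2-[3,5-bis(benzyloxy)phenyl]-2-(2-ethenyl-4,6-dihydroxyphenyl)-1-hydroxyethyl}phenyl methanesulfonate | CS(=O)(=O)Oc1ccc([C@@H](O)[C@H](c2cc(OCc3ccccc3)cc(OCc3ccccc3)c2)c2c(O)cc(O)cc2C=C)cc1
F2 | step 10 | 4-{(2R,3R)-3-[3,5-bis(benzyloxy)-2-ethenylphenyl]oxiran-2-yl}phenyl methanesulfonate | CS(=O)(=O)Oc1ccc([C@H]2O[C@@H]2c2cc(OCc3ccccc3)cc(OCc3ccccc3)c2C=C)cc1
F3 | step 10 | diene: F1 arylated at C3 of its central ring by the benzylic carbon of F2 (new centre R, carbinol S) | CS(=O)(=O)Oc1ccc([C@@H](O)[C@H](c2cc(OCc3ccccc3)cc(OCc3ccccc3)c2)c2c(O)cc(O)c(c2C=C)[C@@H](c2cc(OCc3ccccc3)cc(OCc3ccccc3)c2C=C)[C@H](O)c2ccc(OS(C)(=O)=O)cc2)cc1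
F4 | step 12 | 5-bromoresorcinol carrying at C4 and C6 the (1R,2S)-1-[3,5-bis(benzyloxy)phenyl]-2-hydroxy-2-[4-(mesyloxy)phenyl]ethyl group | CS(=O)(=O)Oc1ccc([C@@H](O)[C@H](c2cc(OCc3ccccc3)cc(OCc3ccccc3)c2)c2c(O)cc(O)c(c2Br)[C@@H](c2cc(OCc3ccccc3)cc(OCc3ccccc3)c2)[C@H](O)c2ccc(OS(C)(=O)=O)cc2)cc1
F5 | step 12 | C2-symmetric bromobenzene fused to two (2R,3R)-trans-2-[4-(mesyloxy)phenyl]-3-[3,5-bis(benzyloxy)phenyl]dihydrofurans | CS(=O)(=O)Oc1ccc([C@@H]2Oc3cc4c([C@@H](c5cc(OCc6ccccc6)cc(OCc6ccccc6)c5)[C@H](c5ccc(OS(C)(=O)=O)cc5)O4)c(Br)c3[C@H]2c2cc(OCc3ccccc3)cc(OCc3ccccc3)c2)cc1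
F6 | step 12 | vinyl analogue of F5 (Br replaced by ethenyl) | CS(=O)(=O)Oc1ccc([C@@H]2Oc3cc4c([C@@H](c5cc(OCc6ccccc6)cc(OCc6ccccc6)c5)[C@H](c5ccc(OS(C)(=O)=O)cc5)O4)c(C=C)c3[C@H]2c2cc(OCc3ccccc3)cc(OCc3ccccc3)c2)cc1
F7 | step 12 | (E)-2-(2,4-dihydroxyphenyl)ethenyl analogue of F5 | CS(=O)(=O)Oc1ccc([C@@H]2Oc3cc4c([C@@H](c5cc(OCc6ccccc6)cc(OCc6ccccc6)c5)[C@H](c5ccc(OS(C)(=O)=O)cc5)O4)c(/C=C/c5ccc(O)cc5O)c3[C@H]2c2cc(OCc3ccccc3)cc(OCc3ccccc3)c2)cc1
F8 | step 11 | 13 with both mesylates cleaved to 4-hydroxyphenyl groups | Oc1ccc([C@@H](O)[C@H](c2cc(OCc3ccccc3)cc(OCc3ccccc3)c2)c2c(O)cc(O)c3c2C=Cc2c(OCc4ccccc4)cc(OCc4ccccc4)cc2[C@H]3[C@H](O)c2ccc(O)cc2)cc1
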